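Amounts first: you charge 0.500 equiv of reagent against the starting material and want to know who ends up ahead, so keep the books of that reagent, the limiting reagent here.

in all of them: starting material 0.27 M; catalyst 4.1 mol%

|  | reagent | second substrate | protic impurity | temperature | remark | time |
|---|---|---|---|---|---|---|
| west | 0.25 equiv | 1 equiv | 0.027 M | 30 °C | run made earlier |  |
| east | 1 equiv | 1 equiv | 0.027 M | 48 °C | run made earlier |  |
| alder | 0.500 equiv | 1.00 equiv | 0.0270 M | 35 °C |  | 80 min |
| birch | 0.500 equiv | 1.00 equiv | 0.0270 M | 60 °C |  | 80 min |

- west (time / min: starting material / %, target / %): 4.00: 90.1, 1.3; 8.00: 87.8, 2.4; 15.0: 84.9, 5.4; 25.0: 82.6, 7.7; 50.0: 77.9, 11.5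
- east (time / min: starting material / %, target / %): 2.00: 81.0, 11.1; 4.00: 71.3, 18.5; 8.00: 58.7, 30.9; 12.0: 50.4, 40.0; 25.0: 35.2, 57.0

(each reading ± 0.5 percentage points)

- which of these there is most of at the end, counted by the starting material in it, alder (target / starting material)
- which of these there is most of at the end, counted by the starting material in it, birch (target / starting material)
- how much there is at the end of the one of these that leads, in percent of the starting material charged: alder
- how much there is at the end of the one of these that leads, in percent of the starting material charged: birch

In the earlier runs the sum of starting material and target reads short by 10.6 % at west's last reading and 9.60 % at east's 12.0 min, close to the 10.0 % that c(protic impurity)/c(starting material) gives. I therefore book that gap as starting material lost one to one to the impurity, and book no reagent against it. That leaves 90.0 % to be shared between starting material and target, and the two stand equal at the crossing line 45.0 %, which is half of that share and past which target leads.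

The reagent ledger then has three entries: nothing to the impurity, nothing to the second substrate that any reading shows, and the rest to target, one for one, or unspent. Crossing needs 90.0 % of the charge entered under target, which is 2.30 reagent lifetimes; I take the rate as first order in c(reagent) and first order in c(starting material), so a lifetime is counted by the rate constant times c(starting material), summed over the time, and c(starting material) falls on the way to the line.

The late windows of the runs give the decay of reagent per unit of c(starting material), counted as a fraction of its charge: 0.0599 min⁻¹ in east and 0.0131 min⁻¹ in west. Carried on in the logarithm, these become 0.0200 min⁻¹ for alder and 0.165 min⁻¹ for birch.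

Over 80 min, alder gets 1.44 lifetimes even with starting material held at its top, fewer than needed, so I expect target under 38.1 % and starting material leading above 51.9 %. Birch gets 5.94 with starting material held at the line, more than needed, so I expect target to lead near 50.0 %, with starting material near 40.0 %.

The forecast, with the impurity taking its share “of SM and of reagent”, gives starting material at 54.5 % for alder and starting material at 50.3 % for birch.

The flask gives alder starting material at 54.0 %, and birch target at 48.9 %.

    starting material + protic impurity → quenched substrate (k = 2.10 M⁻¹ min⁻¹, Ea = 44.0 kJ mol⁻¹)
    2 second substrate → homo dimer (k = 0.0400 M⁻¹ min⁻¹, Ea = 74.0 kJ mol⁻¹)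
    starting material + reagent + catalyst → catalyst + target (k = 8.40 M⁻² min⁻¹, Ea = 59.0 kJ mol⁻¹)
    second substrate + reagent + catalyst → catalyst + second product (k = 0.420 M⁻² min⁻¹, Ea = 36.0 kJ mol⁻¹)
    (constants at 35 °C)

Alder's target of 36.0 % ends under the line of 45.0 % and birch's 48.9 % over it, and the difference in temperature is the main reason: with that difference taken away, birch run at alder's temperature holds 36.0 % of target. Birch's books close with target, 0.850 % as second product and 0.214 % unspent. Charge a neighbour of birch with 0.16 M of starting material, c(protic impurity) unchanged, and the line drops to 41.6 %; at 80.0 min its target stands at 43.2 %, above that line, against 39.9 % of starting material.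

Readings and results are calculated with made-up constants; noise was put on by code.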